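**Plan**
- Ring A, the 4-hydroxy-3-methoxyphenyl ring, is a 1,2,4-trisubstituted benzene with OH para and OMe meta to its benzylic carbon C1. This pattern is that of a 4-alkyl-6-methoxycyclohex-2-enone, so ring A is cut at C1–C2 and C5–C6 into a lactone-bound propanal and 3-methoxybut-3-en-2-one.
- Further back, the C3–OH bond and the C3–CH2Ar link are traced to an (E)-benzylidene lactone (lactone enolate plus O-silylsyringaldehyde), and the lactone C3–C4 bond to an auxiliary-controlled alkylation with a bromoacetate.
- Forward order: the lactone ring first, then the syringyl arm by aldol condensation, then the tertiary carbinol, then ring A by annulation and dehydrogenation, and last the removal of the silyl groups.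
- C4 comes from the alkylation of an (R)-4-benzyloxazolidinone imide. C3 comes from OsO4 addition to the benzylidene face opposite the C4 chain. Neither centre is enolisable afterwards.

Key step: step 13

Assumption: the lactone is numbered O1, C2 (C=O), C3, C4, C5, which makes the target (3S,4R), with the two benzyl groups cis and the C3 hydroxyl trans to the C4 benzyl group; ring A is numbered from its benzylic carbon (OMe on C3, OH on C4).

**Route**

Step 1
Reactants: 1 δ-valerolactone
Product: 2 5-(benzyloxy)pentanoic acid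
Conditions: KOH, BnBr, toluene, reflux; aq. KOH/MeOH; then HCl (aq.)
Reagents that add atoms: benzyl bromide BrCc1ccccc1; potassium hydroxide [K+].[OH-]
Why: Hydroxide opens the lactone and the alkoxide is benzylated in hot toluene (saponification followed by Williamson ether synthesis), any benzyl ester being hydrolysed again before acidification.

Step 2
Reactants: 2 5-(benzyloxy)pentanoic acid; 3 (4R)-4-benzyl-1,3-oxazolidin-2-one
Product: 5 (4R)-4-benzyl-3-[5-(benzyloxy)pentanoyl]-1,3-oxazolidin-2-one, via mixed pivalic anhydride 4 (not isolated)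
Conditions: tBuCOCl, Et3N, THF, −20 °C; then LiCl, 3, −20 °C → rt
Reagents that add atoms: none
Why: Mixed-anhydride N-acylation, in which the oxazolidinone activated by LiCl and Et3N attacks the less hindered pentanoyl carbonyl of the pivalic anhydride.

Step 3
Reactants: 5 (4R)-4-benzyl-3-[5-(benzyloxy)pentanoyl]-1,3-oxazolidin-2-one; 6 tert-butyl bromoacetate
Product: 7 tert-butyl (3S)-3-{[(4R)-4-benzyl-2-oxo-1,3-oxazolidin-3-yl]carbonyl}-6-(benzyloxy)hexanoate
Conditions: NaN(SiMe3)2, THF, −78 °C; then 6, −78 → −40 °C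
Reagents that add atoms: none
Why: Evans alkylation, in which the chelated Z sodium enolate is alkylated by the bromoacetate on the face opposite the benzyl group of the (R)-auxiliary, setting the (S) centre that becomes lactone C4.

Step 4
Reactants: 7 tert-butyl (3S)-3-{[(4R)-4-benzyl-2-oxo-1,3-oxazolidin-3-yl]carbonyl}-6-(benzyloxy)hexanoate
Product: 9 (4S)-4-[3-(benzyloxy)propyl]oxolan-2-one, via hydroxy tert-butyl ester 8 (not isolated)
Conditions: LiBH4, MeOH (1 equiv), THF, 0 °C; then pTsOH·H2O (cat.), toluene, 80 °C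
Reagents that add atoms: none
Why: LiBH4 reduces the activated exocyclic imide carbonyl and leaves the tert-butyl ester (reductive removal of the auxiliary), after which acid-catalysed transesterification closes the γ-lactone without touching the stereocentre.

Step 5
Reactants: 10 syringaldehyde
Product: 11 3,5-dimethoxy-4-(triisopropylsilyloxy)benzaldehyde
Conditions: iPr3SiCl, imidazole, DMF, rt
Reagents that add atoms: chlorotriisopropylsilane CC(C)[Si](Cl)(C(C)C)C(C)C
Why: Imidazole-promoted silylation of the phenol (silyl ether formation), the bulky triisopropylsilyl group being chosen so that the aryl ether should survive the enolate, amine and acid conditions up to step 15.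

Step 6
Reactants: 9 (4S)-4-[3-(benzyloxy)propyl]oxolan-2-one; 11 3,5-dimethoxy-4-(triisopropylsilyloxy)benzaldehyde
Product: 12 (3R,4S)-4-[3-(benzyloxy)propyl]-3-{hydroxy[3,5-dimethoxy-4-(triisopropylsilyloxy)phenyl]methyl}oxolan-2-one (both carbinol epimers)
Conditions: LiN(SiMe3)2, THF, −78 °C; then 11; NH4Cl (aq.)
Reagents that add atoms: none
Why: Aldol addition of the lithium lactone enolate to the aldehyde, which should enter trans to the C4 chain; the configuration of the carbinol carbon is of no account because it is destroyed in step 7.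

Step 7
Reactants: 12 (3R,4S)-4-[3-(benzyloxy)propyl]-3-{hydroxy[3,5-dimethoxy-4-(triisopropylsilyloxy)phenyl]methyl}oxolan-2-one
Product: 14 (3E,4S)-4-[3-(benzyloxy)propyl]-3-[3,5-dimethoxy-4-(triisopropylsilyloxy)benzylidene]oxolan-2-one, via methanesulfonate 13 (not isolated)
Conditions: MsCl, Et3N, CH2Cl2, 0 °C; then DBU, 0 °C → rt
Reagents that add atoms: none
Why: Mesylation and E1cB elimination should give the conjugated benzylidene lactone with the aryl group away from the carbonyl (E), and conjugation with the arene keeps the double bond exocyclic so that C4 is not deprotonated.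

Step 8
Reactants: 14 (3E,4S)-4-[3-(benzyloxy)propyl]-3-[3,5-dimethoxy-4-(triisopropylsilyloxy)benzylidene]oxolan-2-one
Product: 15 (3R,4R)-4-[3-(benzyloxy)propyl]-3-hydroxy-3-{(S)-hydroxy[3,5-dimethoxy-4-(triisopropylsilyloxy)phenyl]methyl}oxolan-2-one
Conditions: OsO4 (cat.), NMO, acetone/H2O, rt
Reagents that add atoms: osmium tetroxide O=[Os](=O)(=O)=O; N-methylmorpholine N-oxide C[N+]1([O-])CCOCC1; water O
Why: Upjohn dihydroxylation adds both oxygens syn to the face of the exocyclic double bond opposite the C4 chain, which allylic 1,3-strain against the aryl group holds pseudo-axial, so the tertiary oxygen at C3 ends up trans to the chain as the target requires (the benzylic carbinol centre formed alongside is removed in step 9).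

Step 9
Reactants: 15 (3R,4R)-4-[3-(benzyloxy)propyl]-3-hydroxy-3-{(S)-hydroxy[3,5-dimethoxy-4-(triisopropylsilyloxy)phenyl]methyl}oxolan-2-one
Product: 16 (3S,4R)-3-[3,5-dimethoxy-4-(triisopropylsilyloxy)benzyl]-3-hydroxy-4-(3-hydroxypropyl)oxolan-2-one
Conditions: H2 (3 atm), Pd(OH)2/C, EtOAc/AcOH, rt → 40 °C
Reagents that add atoms: none
Why: Catalytic hydrogenolysis cleaves the two benzylic C–O bonds, that of the benzyl ether and that of the secondary alcohol on the electron-rich silyloxyarene (assisted by acetic acid), while the tertiary C3–O bond is not benzylic and stays, so C3 keeps the configuration set in step 8.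

Step 10
Reactants: 16 (3S,4R)-3-[3,5-dimethoxy-4-(triisopropylsilyloxy)benzyl]-3-hydroxy-4-(3-hydroxypropyl)oxolan-2-one
Product: 17 (3S,4R)-3-[3,5-dimethoxy-4-(triisopropylsilyloxy)benzyl]-3-(triethylsilyloxy)-4-[3-(triethylsilyloxy)propyl]oxolan-2-one
Conditions: Et3SiOTf, 2,6-lutidine, CH2Cl2, −78 → 0 °C
Reagents that add atoms: triethylsilyl trifluoromethanesulfonate CC[Si](CC)(CC)OS(=O)(=O)C(F)(F)F
Why: The silyl triflate with 2,6-lutidine silylates the primary and the hindered tertiary hydroxyl alike (silyl ether formation), which masks the tertiary oxygen that would otherwise add to the δ-aldehyde as a lactol and divert both the oxidation and the annulation.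

Step 11
Reactants: 17 (3S,4R)-3-[3,5-dimethoxy-4-(triisopropylsilyloxy)benzyl]-3-(triethylsilyloxy)-4-[3-(triethylsilyloxy)propyl]oxolan-2-one
Product: 18 (3S,4R)-3-[3,5-dimethoxy-4-(triisopropylsilyloxy)benzyl]-4-(3-oxopropyl)-3-(triethylsilyloxy)oxolan-2-one
Conditions: (COCl)2, DMSO, CH2Cl2, −78 → −40 °C; then Et3N, −78 °C → rt
Reagents that add atoms: none
Why: Under Swern conditions a primary triethylsilyl ether is attacked by the chlorosulfonium ion and oxidised directly to the aldehyde (oxidative desilylation), whereas the tertiary silyl ether is more hindered and has no carbinol hydrogen and the aryl silyl ether is inert.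

Step 12
Reactants: 19 3,3-dimethoxybutan-2-one
Product: 20 3-methoxybut-3-en-2-one
Conditions: pTsOH·H2O (cat.), hydroquinone (trace), neat, 150 °C, distillation
Reagents that add atoms: none
Why: Acid-catalysed loss of methanol from the dimethyl ketal gives the methyl enol ether (the way 2-methoxypropene is made from 2,2-dimethoxypropane); only the methyl group on the ketal side can lose a proton, and distilling off methanol drives the equilibrium.

Step 13
Reactants: 18 (3S,4R)-3-[3,5-dimethoxy-4-(triisopropylsilyloxy)benzyl]-4-(3-oxopropyl)-3-(triethylsilyloxy)oxolan-2-one; 20 3-methoxybut-3-en-2-one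
Product: 23 (3S,4R)-3-[3,5-dimethoxy-4-(triisopropylsilyloxy)benzyl]-4-[(5-methoxy-4-oxocyclohex-2-en-1-yl)methyl]-3-(triethylsilyloxy)oxolan-2-one (mixture at the two cyclohexenone sp3 carbons), via Michael adduct keto aldehyde 21 (not isolated), via aldol hydroxy ketone 22 (not isolated)
Conditions: freshly distilled 20 (3 equiv), pyrrolidine (30 mol%), AcOH (30 mol%), toluene, slow addition of 18 at 0 °C → rt; then 4 Å sieves, 70 °C
Reagents that add atoms: none
Why: Pyrrolidine converts aldehyde 18 into its enamine, whose β-carbon (the future ring A carbon C1) adds to the unsubstituted terminus of enone 20 to make the C1–C2 bond and, after hydrolysis, keto aldehyde 21; the methyl ketone of 21 then adds as its enamine or enol to the aldehyde (C5–C6 bond, aldol 22) and the β-hydroxy ketone loses water to give 23. The closest known reaction is the secondary-amine-catalysed Michael–aldol (Robinson) annulation of aldehydes with methyl vinyl ketone to 4-substituted cyclohex-2-enones, 20 being a vinyl ketone that carries a methoxyl on its α-carbon. The six-membered carbocycle closes by a 6-(enolendo)-exo-trig aldol reaction, the only ring size open to 21 because every other enol–carbonyl pairing would give a four-membered ring. The two new sp3 centres of the cyclohexenone (C4 and C6) form without control and need none, since both become sp2 carbons of ring A in step 14. What the step must secure is the substitution pattern of ring A, and this is fixed by polarity: the aldehyde α-carbon is the only nucleophile and the enone CH2 the only electrophile in the first bond formation, so the methoxyl ends up next to the carbonyl and the lactone arm at C4. The lactone cannot interfere because C3 is fully substituted and C4 is not α to a carbonyl, the triethylsilyl ether keeps the tertiary oxygen from trapping the aldehyde as a lactol, and slow addition of 18 to excess 20 holds back self-condensation of the aldehyde.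

Step 14
Reactants: 23 (3S,4R)-3-[3,5-dimethoxy-4-(triisopropylsilyloxy)benzyl]-4-[(5-methoxy-4-oxocyclohex-2-en-1-yl)methyl]-3-(triethylsilyloxy)oxolan-2-one
Product: 25 (3S,4R)-3-[3,5-dimethoxy-4-(triisopropylsilyloxy)benzyl]-4-(4-hydroxy-3-methoxybenzyl)-3-(triethylsilyloxy)oxolan-2-one, via cross-conjugated dienone 24 (not isolated)
Conditions: Pd(O2CCF3)2 (5 mol%), 2-(dimethylamino)pyridine (10 mol%), TsOH (20 mol%), O2 (1 atm), DMSO, 80 °C
Reagents that add atoms: none
Why: Palladium-catalysed aerobic dehydrogenation, in which the divalent palladium enolate formed at C6 undergoes β-hydride elimination to dienone 24 that tautomerises to the phenol; with methoxyl at C6 and the lactone arm at C4 only the 4-alkyl-2-methoxyphenol can result, and the lactone centres are untouched.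

Step 15
Reactants: 25 (3S,4R)-3-[3,5-dimethoxy-4-(triisopropylsilyloxy)benzyl]-4-(4-hydroxy-3-methoxybenzyl)-3-(triethylsilyloxy)oxolan-2-one
Product: 26 (3S,4R)-3-hydroxy-3-(4-hydroxy-3,5-dimethoxybenzyl)-4-(4-hydroxy-3-methoxybenzyl)oxolan-2-one (CNP0176953.1)
Conditions: Bu4NF, AcOH, THF, 0 °C → rt
Reagents that add atoms: none
Why: Fluoride cleaves the aryl triisopropylsilyl ether and the tertiary triethylsilyl ether (desilylation through Si–F bond formation), the acetic acid buffer keeps the phenols protonated and the lactone closed, and neither stereocentre can epimerise.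

**Compound list**

1 | δ-valerolactone (oxan-2-one) | O=C1CCCCO1 | starting material
2 | 5-(benzyloxy)pentanoic acid | OC(=O)CCCCOCc1ccccc1 | intermediate
3 | (4R)-4-benzyl-1,3-oxazolidin-2-one | O=C1N[C@H](Cc2ccccc2)CO1 | starting material
4 | 5-(benzyloxy)pentanoic pivalic anhydride | CC(C)(C)C(=O)OC(=O)CCCCOCc1ccccc1 | intermediate (not isolated)
5 | (4R)-4-benzyl-3-[5-(benzyloxy)pentanoyl]-1,3-oxazolidin-2-one | O=C(CCCCOCc1ccccc1)N1[C@H](Cc2ccccc2)COC1=O | intermediate
6 | tert-butyl bromoacetate | CC(C)(C)OC(=O)CBr | starting material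
7 | tert-butyl (3S)-3-{[(4R)-4-benzyl-2-oxo-1,3-oxazolidin-3-yl]carbonyl}-6-(benzyloxy)hexanoate | O=C([C@H](CC(=O)OC(C)(C)C)CCCOCc1ccccc1)N1[C@H](Cc2ccccc2)COC1=O | intermediate
8 | tert-butyl (3S)-6-(benzyloxy)-3-(hydroxymethyl)hexanoate | OC[C@H](CC(=O)OC(C)(C)C)CCCOCc1ccccc1 | intermediate (not isolated)
9 | (4S)-4-[3-(benzyloxy)propyl]oxolan-2-one | O(Cc1ccccc1)CCC[C@@H]2COC(=O)C2 | intermediate
10 | syringaldehyde (4-hydroxy-3,5-dimethoxybenzaldehyde) | COc1cc(C=O)cc(OC)c1O | starting material
11 | 3,5-dimethoxy-4-(triisopropylsilyloxy)benzaldehyde | COc1cc(C=O)cc(OC)c1O[Si](C(C)C)(C(C)C)C(C)C | intermediate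
12 | (3R,4S)-4-[3-(benzyloxy)propyl]-3-{hydroxy[3,5-dimethoxy-4-(triisopropylsilyloxy)phenyl]methyl}oxolan-2-one, both carbinol epimers | O(Cc1ccccc1)CCC[C@@H]2COC(=O)[C@H]2C(O)c3cc(OC)c(O[Si](C(C)C)(C(C)C)C(C)C)c(OC)c3 | intermediate
13 | methanesulfonate of 12 at the benzylic hydroxyl | O(Cc1ccccc1)CCC[C@@H]2COC(=O)[C@H]2C(OS(C)(=O)=O)c3cc(OC)c(O[Si](C(C)C)(C(C)C)C(C)C)c(OC)c3 | intermediate (not isolated)
14 | (3E,4S)-4-[3-(benzyloxy)propyl]-3-[3,5-dimethoxy-4-(triisopropylsilyloxy)benzylidene]oxolan-2-one | O(Cc1ccccc1)CCC[C@@H]2COC(=O)/C2=C/c3cc(OC)c(O[Si](C(C)C)(C(C)C)C(C)C)c(OC)c3 | intermediate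
15 | (3R,4R)-4-[3-(benzyloxy)propyl]-3-hydroxy-3-{(S)-hydroxy[3,5-dimethoxy-4-(triisopropylsilyloxy)phenyl]methyl}oxolan-2-one | O(Cc1ccccc1)CCC[C@@H]2COC(=O)[C@]2(O)[C@@H](O)c3cc(OC)c(O[Si](C(C)C)(C(C)C)C(C)C)c(OC)c3 | intermediate
16 | (3S,4R)-3-[3,5-dimethoxy-4-(triisopropylsilyloxy)benzyl]-3-hydroxy-4-(3-hydroxypropyl)oxolan-2-one | OCCC[C@@H]1COC(=O)[C@]1(O)Cc2cc(OC)c(O[Si](C(C)C)(C(C)C)C(C)C)c(OC)c2 | intermediate
17 | (3S,4R)-3-[3,5-dimethoxy-4-(triisopropylsilyloxy)benzyl]-3-(triethylsilyloxy)-4-[3-(triethylsilyloxy)propyl]oxolan-2-one | CC[Si](CC)(CC)OCCC[C@@H]1COC(=O)[C@]1(O[Si](CC)(CC)CC)Cc2cc(OC)c(O[Si](C(C)C)(C(C)C)C(C)C)c(OC)c2 | intermediate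
18 | (3S,4R)-3-[3,5-dimethoxy-4-(triisopropylsilyloxy)benzyl]-4-(3-oxopropyl)-3-(triethylsilyloxy)oxolan-2-one | O=CCC[C@@H]1COC(=O)[C@]1(O[Si](CC)(CC)CC)Cc2cc(OC)c(O[Si](C(C)C)(C(C)C)C(C)C)c(OC)c2 | intermediate (key-step precursor)
19 | 3,3-dimethoxybutan-2-one | COC(C)(OC)C(C)=O | starting material
20 | 3-methoxybut-3-en-2-one | COC(=C)C(C)=O | intermediate
21 | 4-methoxy-5-oxo-2-{[(3R,4S)-4-[3,5-dimethoxy-4-(triisopropylsilyloxy)benzyl]-5-oxo-4-(triethylsilyloxy)oxolan-3-yl]methyl}hexanal, mixture at the two new centres | O=CC(CC(OC)C(C)=O)C[C@@H]1COC(=O)[C@]1(O[Si](CC)(CC)CC)Cc2cc(OC)c(O[Si](C(C)C)(C(C)C)C(C)C)c(OC)c2 | intermediate (not isolated)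
22 | (3S,4R)-3-[3,5-dimethoxy-4-(triisopropylsilyloxy)benzyl]-4-[(2-hydroxy-5-methoxy-4-oxocyclohexyl)methyl]-3-(triethylsilyloxy)oxolan-2-one, mixture at the cyclohexanone centres | COC1CC(C[C@@H]2COC(=O)[C@]2(O[Si](CC)(CC)CC)Cc3cc(OC)c(O[Si](C(C)C)(C(C)C)C(C)C)c(OC)c3)C(O)CC1=O | intermediate (not isolated)
23 | (3S,4R)-3-[3,5-dimethoxy-4-(triisopropylsilyloxy)benzyl]-4-[(5-methoxy-4-oxocyclohex-2-en-1-yl)methyl]-3-(triethylsilyloxy)oxolan-2-one, mixture at the two cyclohexenone sp3 carbons | COC1CC(C[C@@H]2COC(=O)[C@]2(O[Si](CC)(CC)CC)Cc3cc(OC)c(O[Si](C(C)C)(C(C)C)C(C)C)c(OC)c3)C=CC1=O | intermediate (key-step product)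
24 | (3S,4R)-3-[3,5-dimethoxy-4-(triisopropylsilyloxy)benzyl]-4-[(3-methoxy-4-oxocyclohexa-2,5-dien-1-yl)methyl]-3-(triethylsilyloxy)oxolan-2-one | COC1=CC(C[C@@H]2COC(=O)[C@]2(O[Si](CC)(CC)CC)Cc3cc(OC)c(O[Si](C(C)C)(C(C)C)C(C)C)c(OC)c3)C=CC1=O | intermediate (not isolated)
25 | (3S,4R)-3-[3,5-dimethoxy-4-(triisopropylsilyloxy)benzyl]-4-(4-hydroxy-3-methoxybenzyl)-3-(triethylsilyloxy)oxolan-2-one | COc1cc(C[C@@H]2COC(=O)[C@]2(O[Si](CC)(CC)CC)Cc3cc(OC)c(O[Si](C(C)C)(C(C)C)C(C)C)c(OC)c3)ccc1O | intermediate
26 | (3S,4R)-3-hydroxy-3-(4-hydroxy-3,5-dimethoxybenzyl)-4-(4-hydroxy-3-methoxybenzyl)oxolan-2-one | COc1cc(C[C@@H]2COC(=O)[C@]2(O)Cc3cc(OC)c(O)c(OC)c3)ccc1O | target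

**Step count**

Total: 15 steps. Longest linear sequence: 13 steps (steps 1–4, 6–11 and 13–15); steps 5 and 12 prepare the two side components.

**Steps most likely to fail**

1. Step 13. The conjugate addition of the enamine to the donor-substituted enone may be slow, so that self-condensation of the aldehyde or polymerisation of the enone takes over. The fallback sets out from 18 and changes the nucleophile and the mode of activation. Me3SiCl and Et3N in warm DMF should convert 18 into the trimethylsilyl enol ether F1. A Mukaiyama–Michael addition of F1 to 20 with TiCl4 in CH2Cl2 at −78 °C, where the Lewis acid is held between the carbonyl and methoxyl oxygens of the acceptor, should give keto aldehyde 21 after aqueous work-up, now as an isolated compound. Dibenzylammonium trifluoroacetate in warm toluene should then close and dehydrate 21, and the route is rejoined at 23.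

2. Step 9. Cleavage of the benzylic C–OH bond may stall after the benzyl ether has gone, and forcing it with stronger acid invites loss of the aryl silyl ether. The fallback sets out from 15 and changes the leaving group. Ac2O, pyridine and catalytic DMAP at 0 °C should acetylate only the secondary benzylic hydroxyl and give the benzylic monoacetate F2. H2 over Pd/C in neutral EtOAc should then cleave the benzylic C–OAc bond together with the benzyl ether, and the route is rejoined at 16.

3. Step 14. The dehydrogenation may stop through slow palladation at the methoxy-bearing α-carbon or precipitation of palladium metal, and the acid additive may remove the tertiary silyl ether early. The fallback sets out from 23 and fixes the site of oxidation by enolisation first. LiN(SiMe3)2 and Me3SiCl in THF at −78 °C should give the cross-conjugated trimethylsilyl dienol ether F3. Saegusa–Ito oxidation of F3 with Pd(OAc)2 in MeCN at rt should give dienone 24, which tautomerises, and the route is rejoined at 25.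

**Further compounds**

F1 | step 13 | trimethylsilyl enol ether of aldehyde 18 (E/Z mixture) | C[Si](C)(C)OC=CC[C@@H]1COC(=O)[C@]1(O[Si](CC)(CC)CC)Cc2cc(OC)c(O[Si](C(C)C)(C(C)C)C(C)C)c(OC)c2
F2 | step 9 | benzylic monoacetate of diol 15 | O(Cc1ccccc1)CCC[C@@H]2COC(=O)[C@]2(O)[C@@H](OC(C)=O)c3cc(OC)c(O[Si](C(C)C)(C(C)C)C(C)C)c(OC)c3
F3 | step 14 | trimethylsilyl dienol ether of enone 23 (1-methoxy-2-trimethylsilyloxycyclohexa-1,3-diene carrying the lactone arm at C5) | COC1=C(O[Si](C)(C)C)C=CC(C[C@@H]2COC(=O)[C@]2(O[Si](CC)(CC)CC)Cc3cc(OC)c(O[Si](C(C)C)(C(C)C)C(C)C)c(OC)c3)C1
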